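**Retrosynthetic overview**
- The target comes from the 4Z ten-membered 7(11)-en-12,6-olide by a late, catalyst-controlled epoxidation of C4=C5.
- The ten-membered ring comes from a four-atom ring expansion of a six-membered ketone (ring A, C1–C6) that is spiro-fused at C6 to the butenolide: a C10 radical adds to C1=O and the C1–C6 bond breaks. Ring A has already fixed the Z geometry of C4=C5.
- The C8–C10 side chain comes from Nozaki–Hiyama–Kishi addition of crotonaldehyde at C7, Sharpless kinetic resolution/epoxidation (C8, C9), Mitsunobu methacrylation with inversion at C8, and iodide opening (C10–I, free C9–OH).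
- Ring A comes from a vinylogous Mukaiyama aldol (C5–C6) of 3,4-dibromofuran-2(5H)-one with an aldehyde Weinreb amide, a vinylogous Dieckmann acylation (C1–C6) and dehydration; C13 comes from a Stille hydroxymethylation.
- Ring order: butenolide (purchased) → spiro ring A → ten-membered carbocycle by expansion → oxirane.

Assumption: germacrane numbering is used (C1 ketone, C4/C5 oxirane, C6 lactone O–CH, C7=C11, C8 ester carbon, C9 carbinol, C10 CHMe, C12 lactone C=O, C13 CH2OAc); the spiro carbon C6 is carried as both epimers from the dehydration product to the iodohydrin because the ring expansion erases it; the small building blocks and the L-fructose-derived Shi ketone are taken as purchasable.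

Step 1
Reactants: 1 propanal; 2 N-methoxy-N-methylprop-2-enamide
Product: 4 rac-N-methoxy-N,4-dimethyl-5-oxopentanamide, via enamine 3 (not isolated)
Conditions: pyrrolidine (1.05 equiv), 4 Å MS, Et2O, 0 °C; then 2, MeCN, 80 °C; then aq. AcOH
Reagents that add atoms: none
Why: Stork enamine Michael addition — the pyrrolidine enamine of propanal adds through its α-carbon to the acrylamide and hydrolysis returns the aldehyde; the new centre (C4) is racemic and is erased in step 4.

Step 2
Reactants: 4 rac-N-methoxy-N,4-dimethyl-5-oxopentanamide; 5 3,4-dibromofuran-2(5H)-one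
Product: 7 rac-(4R*,5S*)-5-(3,4-dibromo-5-oxo-2,5-dihydrofuran-2-yl)-N-methoxy-N,4-dimethyl-5-(triethylsilyloxy)pentanamide, via 2-silyloxyfuran 6 (not isolated)
Conditions: 5, Et3SiOTf (1.2 equiv), Et3N (1.1 equiv), CH2Cl2, 0 °C; then 4, −78 °C
Reagents that add atoms: triethylsilyl trifluoromethanesulfonate, CC[Si](CC)(CC)OS(=O)(=O)C(F)(F)F
Why: Vinylogous Mukaiyama aldol reaction — soft enolisation gives silyloxyfuran 6, which attacks the aldehyde through the furan γ-carbon (future C6) with silyl transfer to the aldolate; Felkin–Anh addition to the α-methyl aldehyde gives the 4,5-syn pair needed in step 4, and the lactone carbon forms as both epimers, which does not matter.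

Step 3
Reactants: 7 rac-(4R*,5S*)-5-(3,4-dibromo-5-oxo-2,5-dihydrofuran-2-yl)-N-methoxy-N,4-dimethyl-5-(triethylsilyloxy)pentanamide
Product: 9 rac-(9R*,10S*)-3,4-dibromo-10-hydroxy-9-methyl-1-oxaspiro[4.5]dec-3-ene-2,6-dione, via silyl ether ketone 8 (not isolated)
Conditions: LiN(SiMe3)2 (1.15 equiv), THF, −78 → −30 °C; then 1 M HCl, THF, 0 °C → rt
Reagents that add atoms: none
Why: Vinylogous Dieckmann (Claisen-type) acylation — γ-deprotonation gives the lithium furanolate, which closes six-membered ring A on the Weinreb amide (the chelated tetrahedral adduct blocks retro-Claisen) and creates the spiro carbon C6; acid then releases ketone 8 and cleaves its silyl ether, and the low temperature is meant to keep β-elimination of the silyloxy group slower than ring closure.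

Step 4
Reactants: 9 rac-(9R*,10S*)-3,4-dibromo-10-hydroxy-9-methyl-1-oxaspiro[4.5]dec-3-ene-2,6-dione
Product: 10 rac-3,4-dibromo-9-methyl-1-oxaspiro[4.5]deca-3,9-diene-2,6-dione
Conditions: Burgess reagent (MeO2CN−SO2N+Et3, 2 equiv), PhMe, 70 °C
Reagents that add atoms: none
Why: Burgess dehydration (syn elimination through the sulfamate) — C6 is quaternary, so the only β-hydrogen is the cis C4–H, and the C4=C5 alkene forms inside the six-membered ring, which fixes the Z geometry the target needs.

Step 5
Reactants: 10 rac-3,4-dibromo-9-methyl-1-oxaspiro[4.5]deca-3,9-diene-2,6-dione; 11 (E)-but-2-enal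
Product: 12 3-bromo-4-[(E)-1-hydroxybut-2-enyl]-9-methyl-1-oxaspiro[4.5]deca-3,9-diene-2,6-dione (all four stereoisomers)
Conditions: CrCl2 (4 equiv), NiCl2 (5 mol %), 11 (2 equiv), DMF, rt
Reagents that add atoms: none
Why: Nozaki–Hiyama–Kishi coupling — zerovalent nickel inserts into the more electron-poor C–Br bond β to the lactone carbonyl (C7), and the alkenyl species of trivalent chromium adds 1,2 to the enal and not to the ketone; C8 forms racemic and is resolved in step 8.

Step 6
Reactants: 12 3-bromo-4-[(E)-1-hydroxybut-2-enyl]-9-methyl-1-oxaspiro[4.5]deca-3,9-diene-2,6-dione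
Product: 13 4-[(E)-1-hydroxybut-2-enyl]-3-(hydroxymethyl)-9-methyl-1-oxaspiro[4.5]deca-3,9-diene-2,6-dione
Conditions: Bu3SnCH2OH (1.5 equiv), Pd(PPh3)4 (8 mol %), dioxane, 90 °C
Reagents that add atoms: (tributylstannyl)methanol Bu3SnCH2OH, CCCC[Sn](CO)(CCCC)CCCC
Why: Stille–Kosugi cross-coupling — the remaining α-bromide couples with the hydroxymethyl stannane and installs C13; it is done before the methacrylate is present so that no intramolecular Heck reaction can compete.

Step 7
Reactants: 13 4-[(E)-1-hydroxybut-2-enyl]-3-(hydroxymethyl)-9-methyl-1-oxaspiro[4.5]deca-3,9-diene-2,6-dione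
Product: 14 [4-[(E)-1-hydroxybut-2-enyl]-9-methyl-2,6-dioxo-1-oxaspiro[4.5]deca-3,9-dien-3-yl]methyl acetate
Conditions: Ac2O (1.1 equiv), 2,4,6-collidine, CH2Cl2, −20 °C
Reagents that add atoms: acetic anhydride, CC(=O)OC(C)=O
Why: Selective acylation — the unhindered primary allylic alcohol is acetylated much faster than the hindered secondary C8 carbinol.

Step 8
Reactants: 14 [4-[(E)-1-hydroxybut-2-enyl]-9-methyl-2,6-dioxo-1-oxaspiro[4.5]deca-3,9-dien-3-yl]methyl acetate
Product: 15 [4-[(S)-hydroxy[(2S,3S)-3-methyloxiran-2-yl]methyl]-9-methyl-2,6-dioxo-1-oxaspiro[4.5]deca-3,9-dien-3-yl]methyl acetate (both C6 epimers)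
Conditions: Ti(OiPr)4 (0.2 equiv), L-(+)-diisopropyl tartrate (0.3 equiv), t-BuOOH (0.6 equiv), 4 Å MS, CH2Cl2, −20 °C
Reagents that add atoms: tert-butyl hydroperoxide, CC(C)(C)OO
Why: Sharpless kinetic resolution/asymmetric epoxidation — with the L-(+)-tartrate the carbinol enantiomers that are R at C8 (the descriptor becomes S in 15 only through the priority change) are epoxidised fast and erythro-selectively at the propenyl group, which sets C9 and the C8 configuration that step 9 inverts, while the other carbinol enantiomers stay behind (yield at most 50 %).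

Step 9
Reactants: 15 [4-[(S)-hydroxy[(2S,3S)-3-methyloxiran-2-yl]methyl]-9-methyl-2,6-dioxo-1-oxaspiro[4.5]deca-3,9-dien-3-yl]methyl acetate; 16 2-methylprop-2-enoic acid
Product: 17 (R)-[3-(acetoxymethyl)-9-methyl-2,6-dioxo-1-oxaspiro[4.5]deca-3,9-dien-4-yl][(2R,3S)-3-methyloxiran-2-yl]methyl 2-methylprop-2-enoate
Conditions: PPh3, diisopropyl azodicarboxylate, 16, PhMe, 0 °C → rt
Reagents that add atoms: none
Why: Mitsunobu esterification — SN2 displacement of the activated C8 oxygen by methacrylate inverts C8 to the 8R configuration of the target (threo to C9) and installs the ester in the same operation.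

Step 10
Reactants: 17 (R)-[3-(acetoxymethyl)-9-methyl-2,6-dioxo-1-oxaspiro[4.5]deca-3,9-dien-4-yl][(2R,3S)-3-methyloxiran-2-yl]methyl 2-methylprop-2-enoate
Product: 18 (1R,2S,3R)-1-[3-(acetoxymethyl)-9-methyl-2,6-dioxo-1-oxaspiro[4.5]deca-3,9-dien-4-yl]-2-hydroxy-3-iodobutyl 2-methylprop-2-enoate
Conditions: MgI2 (1.5 equiv), PhMe–Et2O, −60 → −20 °C; aq. Na2S2O3
Reagents that add atoms: magnesium iodide MgI2, [Mg+2].[I-].[I-]
Why: Lewis-acid-assisted SN2 opening of a 2,3-epoxy ester — iodide attacks C10, the carbon remote from the electron-withdrawing C8 acyloxy group, so C9 keeps its configuration and becomes the free C9 alcohol of the target; the configuration at C10 is irrelevant.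

Step 11
Reactants: 18 (1R,2S,3R)-1-[3-(acetoxymethyl)-9-methyl-2,6-dioxo-1-oxaspiro[4.5]deca-3,9-dien-4-yl]-2-hydroxy-3-iodobutyl 2-methylprop-2-enoate
Product: 19 (4Z,6R,8R,9R,10S)-13-acetoxy-9-hydroxy-8-(2-methylprop-2-enoyloxy)-1-oxogermacra-4,7(11)-dien-12,6-olide
Conditions: (Me3Si)3SiH (1.3 equiv) and 2,2′-azobis(2-methylpropionitrile) (0.2 equiv) added by syringe pump over 6 h, PhH (2 mM), 80 °C
Reagents that add atoms: none
Why: Proposed new method: a four-atom Dowd–Beckwith-type ring expansion in which the silyl radical abstracts iodine, the secondary C10 radical adds 6-exo to the electron-poor α-acyloxy ketone C1, and the alkoxy radical undergoes β-scission of C1–C6 because this releases a furanone γ-radical stabilised by the ring oxygen, the lactone carbonyl and the C4=C5 alkene, after which hydrogen transfer from the silane to C6 ends the chain; the closest known reaction is the Dowd–Beckwith ring expansion of α-(ω-haloalkyl) β-keto esters; C10 (S) is expected from a chair transition state with the methyl equatorial and the C8 ester and C9 hydroxyl axial (1,3-allylic strain with the C11 substituent, OH···O=C hydrogen bond), C6 (R) from hydrogen delivery to the face opposite the C8 ester, and both C6 epimers of 18 converge on the same radical.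

Step 12
Reactants: 19 (4Z,6R,8R,9R,10S)-13-acetoxy-9-hydroxy-8-(2-methylprop-2-enoyloxy)-1-oxogermacra-4,7(11)-dien-12,6-olide
Product: 20 (4R,5S,6S,8R,9R,10S)-13-acetoxy-4,5-epoxy-9-hydroxy-8-(2-methylprop-2-enoyloxy)-1-oxogermacr-7(11)-en-12,6-olide (CNP0185951.2)
Conditions: 1,2:4,5-di-O-isopropylidene-β-L-erythro-2,3-hexodiulo-2,6-pyranose (L-fructose-derived Shi ketone, 1.5 equiv), KHSO5 (as the triple salt 2KHSO5·KHSO4·K2SO4), NaHCO3, MeCN–H2O (pH 7.5–8), 0 °C
Reagents that add atoms: potassium peroxymonosulfate KHSO5, [K+].[O-]S(=O)(=O)OO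
Why: Shi asymmetric epoxidation — the chiral dioxirane reacts only with the electron-rich trisubstituted C4=C5 alkene (butenolide and methacrylate are electron-poor), and by the spiro transition-state model the L-fructose-derived ketone should deliver oxygen to the face that gives the 4R,5S oxirane (the D-fructose ketone gives the opposite sense for this substitution pattern); the Z alkene gives the cis-fused oxirane, and near-neutral pH protects the base-sensitive butenolide and β-hydroxy ketone.

**Compound list**
1 | propanal | CCC=O | starting material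
2 | N-methoxy-N-methylprop-2-enamide | C=CC(=O)N(C)OC | starting material
3 | (E)-1-(prop-1-enyl)pyrrolidine (formed in the flask) | C/C=C/N1CCCC1 | intermediate
4 | rac-N-methoxy-N,4-dimethyl-5-oxopentanamide | CC(C=O)CCC(=O)N(C)OC | intermediate
5 | 3,4-dibromofuran-2(5H)-one | O=C1OCC(Br)=C1Br | starting material
6 | 3,4-dibromo-2-(triethylsilyloxy)furan (formed in the flask) | CC[Si](CC)(CC)Oc1occ(Br)c1Br | intermediate
7 | rac-(4R*,5S*)-5-(3,4-dibromo-5-oxo-2,5-dihydrofuran-2-yl)-N-methoxy-N,4-dimethyl-5-(triethylsilyloxy)pentanamide (one enantiomer drawn; both epimers at the lactone carbon) | CC[Si](CC)(CC)O[C@@H]([C@H](C)CCC(=O)N(C)OC)C1OC(=O)C(Br)=C1Br | intermediate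
8 | rac-(9R*,10S*)-3,4-dibromo-9-methyl-10-(triethylsilyloxy)-1-oxaspiro[4.5]dec-3-ene-2,6-dione (formed in the flask; both spiro epimers) | CC[Si](CC)(CC)O[C@H]1[C@H](C)CCC(=O)C12OC(=O)C(Br)=C2Br | intermediate
9 | rac-(9R*,10S*)-3,4-dibromo-10-hydroxy-9-methyl-1-oxaspiro[4.5]dec-3-ene-2,6-dione (both spiro epimers) | O[C@H]1[C@H](C)CCC(=O)C12OC(=O)C(Br)=C2Br | intermediate
10 | rac-3,4-dibromo-9-methyl-1-oxaspiro[4.5]deca-3,9-diene-2,6-dione | O=C1CCC(C)=CC12OC(=O)C(Br)=C2Br | intermediate
11 | (E)-but-2-enal | C/C=C/C=O | starting material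
12 | 3-bromo-4-[(E)-1-hydroxybut-2-enyl]-9-methyl-1-oxaspiro[4.5]deca-3,9-diene-2,6-dione (racemic at the carbinol and spiro carbons) | C/C=C/C(O)C1=C(Br)C(=O)OC12C=C(C)CCC2=O | intermediate
13 | 4-[(E)-1-hydroxybut-2-enyl]-3-(hydroxymethyl)-9-methyl-1-oxaspiro[4.5]deca-3,9-diene-2,6-dione (racemic at the carbinol and spiro carbons) | C/C=C/C(O)C1=C(CO)C(=O)OC12C=C(C)CCC2=O | intermediate
14 | [4-[(E)-1-hydroxybut-2-enyl]-9-methyl-2,6-dioxo-1-oxaspiro[4.5]deca-3,9-dien-3-yl]methyl acetate (racemic at the carbinol and spiro carbons) | C/C=C/C(O)C1=C(COC(C)=O)C(=O)OC12C=C(C)CCC2=O | intermediate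
15 | [4-[(S)-hydroxy[(2S,3S)-3-methyloxiran-2-yl]methyl]-9-methyl-2,6-dioxo-1-oxaspiro[4.5]deca-3,9-dien-3-yl]methyl acetate (8S,9S,10S; both spiro epimers) | O[C@H]([C@@H]1O[C@H]1C)C2=C(COC(C)=O)C(=O)OC23C=C(C)CCC3=O | intermediate
16 | 2-methylprop-2-enoic acid | C=C(C)C(=O)O | starting material
17 | (R)-[3-(acetoxymethyl)-9-methyl-2,6-dioxo-1-oxaspiro[4.5]deca-3,9-dien-4-yl][(2R,3S)-3-methyloxiran-2-yl]methyl 2-methylprop-2-enoate (8R,9R,10S; both spiro epimers) | C=C(C)C(=O)O[C@@H]([C@@H]1O[C@H]1C)C2=C(COC(C)=O)C(=O)OC23C=C(C)CCC3=O | intermediate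
18 | (1R,2S,3R)-1-[3-(acetoxymethyl)-9-methyl-2,6-dioxo-1-oxaspiro[4.5]deca-3,9-dien-4-yl]-2-hydroxy-3-iodobutyl 2-methylprop-2-enoate (both spiro epimers) | C=C(C)C(=O)O[C@@H]([C@H](O)[C@H](I)C)C2=C(COC(C)=O)C(=O)OC23C=C(C)CCC3=O | intermediate
19 | (4Z,6R,8R,9R,10S)-13-acetoxy-9-hydroxy-8-(2-methylprop-2-enoyloxy)-1-oxogermacra-4,7(11)-dien-12,6-olide, i.e. (4R,5R,6S,10Z,11aR)-3-(acetoxymethyl)-5-hydroxy-6,10-dimethyl-2,7-dioxo-2,4,5,6,7,8,9,11a-octahydrocyclodeca[b]furan-4-yl 2-methylprop-2-enoate | C=C(C)C(=O)O[C@@H]1C2=C(COC(C)=O)C(=O)O[C@@H]2/C=C(C)\CCC(=O)[C@@H](C)[C@H]1O | intermediate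
20 | (4R,5S,6S,8R,9R,10S)-13-acetoxy-4,5-epoxy-9-hydroxy-8-(2-methylprop-2-enoyloxy)-1-oxogermacr-7(11)-en-12,6-olide (CNP0185951.2) | C=C(C)C(=O)O[C@@H]1C2=C(COC(C)=O)C(=O)O[C@@H]2[C@@H]2O[C@]2(C)CCC(=O)[C@@H](C)[C@H]1O | target

**Step count**
Total steps: 12. Longest linear sequence: 12 (1/2 → 4 → 7 → 9 → 10 → 12 → 13 → 14 → 15 → 17 → 18 → 19 → 20).

**Three steps most likely to fail**

Step 11 (the proposed new ring expansion). The C10 radical could add to C5 of the ring-A alkene instead of C1=O. The delocalised radical could take hydrogen at C4 or C11 instead of C6, or on the wrong face of C6. C10 could form as the wrong epimer, and the silyl radical could add to the methacrylate, although iodine abstraction should be faster. The fallback uses known chemistry and sets out from 17. Cp2TiCl (trivalent titanium, made from Cp2TiCl2 and Zn, THF, rt) opens the oxirane reductively, and the C10 radical adds to the titanium-bound ketone in a titanocene epoxide–carbonyl cyclisation, which gives after work-up the tricyclic 1,9-diol F1. Catalytic 1,8-diazabicyclo[5.4.0]undec-7-ene (CH2Cl2, 0 °C) then opens F1 in a separate ionic step, a retro-vinylogous-aldol fragmentation in which the C1 alkoxide expels the furanolate and C6 is protonated. This comes back to the route at 19.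

Step 12 (face selectivity of the epoxidation on a flexible ten-membered ring; base sensitivity of the product). The fallback sets out from 19. N-Bromosuccinimide in THF–H2O (0 °C) forms the bromonium ion on the exposed face and water opens it at the tertiary C4 from the other side, which gives the bromohydrin F2. Ag2O (THF, rt) then closes the oxirane by displacing bromide at C5 with inversion. The oxygen therefore ends on the face opposite to the one attacked first, which is the remedy if direct oxygen transfer prefers the wrong face. This comes back to the route at 20.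

Step 3 (spiro ring closure; β-elimination of the silyloxy group from the furanolate may win). The fallback sets out from 7 and avoids the basic furanolate. Cp2Zr(H)Cl (THF, rt) reduces the Weinreb amide to the aldehyde F3. Et3SiOTf/Et3N and then BF3·OEt2 (−78 °C) effect an intramolecular vinylogous Mukaiyama aldol reaction to the spiro alcohol F4. Dess–Martin periodinane oxidises F4 to 8, and 1 M HCl removes the silyl group. This comes back to the route at 9.

**Further compounds**
F1 | step 11 | tricyclic 1,9-diol from 17: C1–C10 bond formed and C1–C6 bond kept (ring A C1–C6 with C1 tertiary OH; ring B C1,C6–C10; butenolide; 8R,9R,10S; C1 and C6 as formed) | C=C(C)C(=O)O[C@@H]1C2=C(COC(C)=O)C(=O)OC23C=C(C)CCC3(O)[C@@H](C)[C@H]1O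
F2 | step 12 | (4R,5R,6S,8R,9R,10S)-13-acetoxy-5-bromo-4,9-dihydroxy-8-(2-methylprop-2-enoyloxy)-1-oxogermacr-7(11)-en-12,6-olide | C=C(C)C(=O)O[C@@H]1C2=C(COC(C)=O)C(=O)O[C@@H]2[C@@H](Br)[C@@](O)(C)CCC(=O)[C@@H](C)[C@H]1O
F3 | step 3 | rac-(4R*,5S*)-5-(3,4-dibromo-5-oxo-2,5-dihydrofuran-2-yl)-4-methyl-5-(triethylsilyloxy)pentanal | CC[Si](CC)(CC)O[C@@H]([C@H](C)CCC=O)C1OC(=O)C(Br)=C1Br
F4 | step 3 | rac-(9R*,10S*)-3,4-dibromo-6-hydroxy-9-methyl-10-(triethylsilyloxy)-1-oxaspiro[4.5]dec-3-en-2-one | CC[Si](CC)(CC)O[C@H]1[C@H](C)CCC(O)C12OC(=O)C(Br)=C2Br
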